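**Retrosynthetic overview**
1. Target 13 ⇐ Suzuki–Miyaura coupling at C5: aryl chloride 11 + (E)-prop-1-enylboronic acid 12.
2. 11 ⇐ intramolecular inverse-electron-demand Diels–Alder / retro-Diels–Alder (loss of N2) of alkynyl pyridazinyl ether 9; the benzene ring and the dihydrofuran ring close together in this step.
3. 9 ⇐ SNAr C–O bond formation between anti-homopropargylic alcohol 6 and 3,6-dichloro-4-methoxypyridazine 7.
4. 6 ⇐ Marshall anti-propargylation of 3,4,5-trimethoxybenzaldehyde 3 with the allenylzinc from (S)-but-3-yn-2-yl mesylate 2; both stereocentres are set here.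
5. Ring order: the trimethoxyphenyl ring is bought; the benzo ring and the dihydrofuran ring form together in step 4.

Assumption: the SMILES is read as the (2R,3R)-trans isomer; the transient allenylzinc and its aldehyde adduct are drawn as ethylzinc species.

**Step 1**
Reactants: 1 (S)-but-3-yn-2-ol
Product: 2 (S)-but-3-yn-2-yl methanesulfonate
Conditions: MsCl, Et3N, CH2Cl2, −78 → 0 °C
Reagents that add atoms: methanesulfonyl chloride, CS(=O)(=O)Cl
Why: Mesylation (O-sulfonylation) makes the leaving group needed for palladium insertion by reaction at oxygen only, so the S carbon is untouched and no new stereocentre arises.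

**Step 2**
Reactants: 2 (S)-but-3-yn-2-yl methanesulfonate; 3 3,4,5-trimethoxybenzaldehyde
Product: 6 (1R,2R)-2-methyl-1-(3,4,5-trimethoxyphenyl)but-3-yn-1-ol, via (M)-buta-1,2-dienyl(ethyl)zinc 4 (not isolated), via ethylzinc alkoxide 5 (not isolated)
Conditions: Pd(OAc)2 (5 mol%), PPh3 (5 mol%), Et2Zn (3 equiv), THF, −78 → −20 °C; aq NH4Cl
Reagents that add atoms: diethylzinc, CC[Zn]CC (its zinc and one ethyl group are held only in 4 and 5)
Why: Marshall propargylation, in which zerovalent palladium (from Pd(OAc)2 and Et2Zn) displaces the mesylate in an anti SN2' sense, transmetalation gives allenylzinc 4 of M helicity, and 4 adds to the aldehyde through a closed SE2' transition state on the zinc-bearing face with the aryl group turned away from the methyl group, so that C2 (R) comes from 2 by chirality transfer with net inversion and C1 (R) from the anti preference of the cyclic transition state.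

**Step 3**
Reactants: 6 (1R,2R)-2-methyl-1-(3,4,5-trimethoxyphenyl)but-3-yn-1-ol; 7 3,6-dichloro-4-methoxypyridazine
Product: 9 3-chloro-4-methoxy-6-{[(1R,2R)-2-methyl-1-(3,4,5-trimethoxyphenyl)but-3-yn-1-yl]oxy}pyridazine, via sodium alkoxide 8 (not isolated)
Conditions: NaH (1.05 equiv), THF, 0 °C; then 7 (1.1 equiv), 15-crown-5, 0 °C → rt
Reagents that add atoms: sodium hydride, [Na+].[H-] (its sodium is held only in 8)
Why: Nucleophilic aromatic substitution (SNAr) by the alkoxide should occur once and at C6 of 7, the carbon meta to the methoxy group and flanked only by H, whereas C3 is deactivated and shielded by the ortho methoxy donor, and because only the O–H bond of 6 is engaged both stereocentres are kept.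

**Step 4**
Reactants: 9 3-chloro-4-methoxy-6-{[(1R,2R)-2-methyl-1-(3,4,5-trimethoxyphenyl)but-3-yn-1-yl]oxy}pyridazine
Product: 11 (2R,3R)-5-chloro-6-methoxy-3-methyl-2-(3,4,5-trimethoxyphenyl)-2,3-dihydro-1-benzofuran, via azo-bridged cycloadduct 10 (not isolated)
Conditions: 1,3,5-triisopropylbenzene (0.02 M), BHT (10 mol%), 230 °C, sealed tube, 24 h (−N2)
Reagents that add atoms: none
Why: Intramolecular inverse-electron-demand Diels–Alder reaction of the alkoxypyridazine (diene termini C3 and C6) with the tethered terminal alkyne, followed by retro-Diels–Alder loss of N2 from 10, is a known reaction type leading from 3-(but-3-ynyloxy)pyridazines to 2,3-dihydrobenzofurans, and here it closes the benzene ring and the dihydrofuran ring in one operation with the chlorine and methoxy positions fixed by the diazine, while the two tether stereocentres pass unchanged into the trans C2/C3 pair.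

**Step 5**
Reactants: 11 (2R,3R)-5-chloro-6-methoxy-3-methyl-2-(3,4,5-trimethoxyphenyl)-2,3-dihydro-1-benzofuran; 12 (E)-prop-1-enylboronic acid
Product: 13 (2R,3R)-6-methoxy-3-methyl-5-[(E)-prop-1-en-1-yl]-2-(3,4,5-trimethoxyphenyl)-2,3-dihydro-1-benzofuran
Conditions: Pd(OAc)2 (2 mol%), SPhos (4 mol%), K3PO4 (3 equiv), toluene/H2O 10:1, 90 °C
Reagents that add atoms: none
Why: Suzuki–Miyaura coupling of the electron-rich aryl chloride, enabled by the bulky electron-rich ligand 2-dicyclohexylphosphino-2',6'-dimethoxybiphenyl (SPhos), transfers the propenyl group with retention of the E geometry under mildly basic conditions that leave the C2 and C3 stereocentres untouched.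

**Compound list**
1 | (S)-but-3-yn-2-ol | C#C[C@H](C)O | starting material
2 | (S)-but-3-yn-2-yl methanesulfonate | C#C[C@H](C)OS(C)(=O)=O | intermediate
3 | 3,4,5-trimethoxybenzaldehyde | COc1cc(C=O)cc(OC)c1OC | starting material
4 | (M)-buta-1,2-dien-1-yl(ethyl)zinc | CC[Zn]C([H])=[C@]=C([H])C | intermediate (not isolated)
5 | ethylzinc (1R,2R)-2-methyl-1-(3,4,5-trimethoxyphenyl)but-3-yn-1-olate | C#C[C@@H](C)[C@@H](O[Zn]CC)c1cc(OC)c(OC)c(OC)c1 | intermediate (not isolated)
6 | (1R,2R)-2-methyl-1-(3,4,5-trimethoxyphenyl)but-3-yn-1-ol (anti) | C#C[C@@H](C)[C@@H](O)c1cc(OC)c(OC)c(OC)c1 | intermediate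
7 | 3,6-dichloro-4-methoxypyridazine | COc1cc(Cl)nnc1Cl | starting material
8 | sodium (1R,2R)-2-methyl-1-(3,4,5-trimethoxyphenyl)but-3-yn-1-olate | C#C[C@@H](C)[C@@H]([O-])c1cc(OC)c(OC)c(OC)c1.[Na+] | intermediate (not isolated)
9 | 3-chloro-4-methoxy-6-{[(1R,2R)-2-methyl-1-(3,4,5-trimethoxyphenyl)but-3-yn-1-yl]oxy}pyridazine | C#C[C@@H](C)[C@@H](Oc1cc(OC)c(Cl)nn1)c1cc(OC)c(OC)c(OC)c1 | intermediate
10 | azo-bridged cycloadduct: 2,3-diazabicyclo[2.2.2]octa-2,5,7-triene fused to the (2R,3R)-dihydrofuran ring, Cl and the ring oxygen on the bridgeheads (bridgehead configuration not specified; both forms give 11) | C[C@@H]1C2=CC3(Cl)N=NC2(O[C@H]1c1cc(OC)c(OC)c(OC)c1)C=C3OC | intermediate (not isolated)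
11 | (2R,3R)-5-chloro-6-methoxy-3-methyl-2-(3,4,5-trimethoxyphenyl)-2,3-dihydro-1-benzofuran | Clc1cc2c(cc1OC)O[C@@H](c1cc(OC)c(OC)c(OC)c1)[C@@H]2C | intermediate
12 | (E)-prop-1-enylboronic acid | C/C=C/B(O)O | starting material
13 | (2R,3R)-6-methoxy-3-methyl-5-[(E)-prop-1-en-1-yl]-2-(3,4,5-trimethoxyphenyl)-2,3-dihydro-1-benzofuran | C/C=C/c1cc2c(cc1OC)O[C@@H](c1cc(OC)c(OC)c(OC)c1)[C@@H]2C | target

**Totals**
Total steps: 5. Longest linear sequence: 5 (1 → 2 → 6 → 9 → 11 → 13).

**Steps most likely to fail**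

Step 4. The methoxy-substituted pyridazine is an electron-rich, slow diene. At 230 °C the secondary benzylic pyridazinyl ether may eliminate or ionise, costing yield or stereochemical purity. The fallback sets out from 6 and comes back at 13.
- Alcohol 6 is treated with KH and trichloroethene in THF, which gives 5-[(1R,2R)-1-{[(E)-1,2-dichloroethenyl]oxy}-2-methylbut-3-yn-1-yl]-1,2,3-trimethoxybenzene F8 in the flask.
- n-BuLi (−78 → −40 °C) and a MeOH quench convert it into the ynol ether diyne 5-[(1R,2R)-1-(ethynyloxy)-2-methylbut-3-yn-1-yl]-1,2,3-trimethoxybenzene F9.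
- Separately, methoxyethyne F10 (chloroacetaldehyde dimethyl acetal, NaNH2, liquid NH3) is treated with n-BuLi and ZnCl2 and coupled with (E)-1-bromoprop-1-ene under Pd(PPh3)4 to give (E)-1-methoxypent-3-en-1-yne F11.
- F9 and F11 undergo a [2+2+2] cyclotrimerisation with [Rh(cod)2]BF4 and 2,2'-bis(diphenylphosphino)-1,1'-binaphthyl in CH2Cl2 at room temperature. This again closes the benzene and dihydrofuran rings together, at a temperature where the benzylic ether is safe.
- Head-to-tail pairing of the two alkoxyalkyne units (meta-dioxygenated arene) should favour 13. The isomer with OMe and propenyl exchanged is the likely by-product and would be separated.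

Step 3. The alkoxide may attack C3 of 7 (next to OMe) instead of C6; that ether would lead to the 7-methoxy isomer after cycloaddition. The fallback sets out from 6 and comes back at 13.
- Alkoxide 8 is made as before and reacted with commercial 3-chloro-5-methoxypyridazine, which has a single leaving group, to give 5-methoxy-3-{[(1R,2R)-2-methyl-1-(3,4,5-trimethoxyphenyl)but-3-yn-1-yl]oxy}pyridazine F4.
- The same thermal cycloaddition, through the chlorine-free azo-bridged cycloadduct F5, gives (2R,3R)-6-methoxy-3-methyl-2-(3,4,5-trimethoxyphenyl)-2,3-dihydro-1-benzofuran F6.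
- NBS in MeCN at 0 °C brominates C5, which is para to the ring oxygen and ortho to OMe, giving (2R,3R)-5-bromo-6-methoxy-3-methyl-2-(3,4,5-trimethoxyphenyl)-2,3-dihydro-1-benzofuran F7.
- F7 is coupled with 12 under the conditions of step 5 to give 13.

Step 2. Aromatic aldehydes give lower anti:syn ratios in this reaction than aliphatic ones, and the transient allenylzinc can partly racemise. The fallback sets out from 1 and comes back at 6.
- 1 is converted with methyl chloroformate and pyridine into (S)-but-3-yn-2-yl methyl carbonate F1.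
- Copper-catalysed anti SN2' borylation (CuCl, KOt-Bu, 4,5-bis(diphenylphosphino)-9,9-dimethylxanthene, B2pin2, THF) gives the isolable, configurationally stable (M)-2-(buta-1,2-dien-1-yl)-4,4,5,5-tetramethyl-1,3,2-dioxaborolane F2.
- F2 adds to aldehyde 3 in toluene at −30 °C under the matched enantiomer of 3,3'-bis(2,4,6-triisopropylphenyl)-1,1'-binaphthyl-2,2'-diyl hydrogen phosphate. The closed chair transition state gives 2-{[(1R,2R)-2-methyl-1-(3,4,5-trimethoxyphenyl)but-3-yn-1-yl]oxy}-4,4,5,5-tetramethyl-1,3,2-dioxaborolane F3, which is hydrolysed on work-up to 6.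

**Further compounds**
F1 | step 2 | (S)-but-3-yn-2-yl methyl carbonate | C#C[C@H](C)OC(=O)OC
F2 | step 2 | (M)-2-(buta-1,2-dien-1-yl)-4,4,5,5-tetramethyl-1,3,2-dioxaborolane | CC1(C)OB(OC1(C)C)C([H])=[C@]=C([H])C
F3 | step 2 | 2-{[(1R,2R)-2-methyl-1-(3,4,5-trimethoxyphenyl)but-3-yn-1-yl]oxy}-4,4,5,5-tetramethyl-1,3,2-dioxaborolane | C#C[C@@H](C)[C@@H](OB1OC(C)(C)C(C)(C)O1)c1cc(OC)c(OC)c(OC)c1
F4 | step 3 | 5-methoxy-3-{[(1R,2R)-2-methyl-1-(3,4,5-trimethoxyphenyl)but-3-yn-1-yl]oxy}pyridazine | C#C[C@@H](C)[C@@H](Oc1cc(OC)cnn1)c1cc(OC)c(OC)c(OC)c1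
F5 | step 3 | azo-bridged cycloadduct of F4 (chlorine-free analogue of 10, bridgehead configuration not specified) | C[C@@H]1C2=CC3N=NC2(O[C@H]1c1cc(OC)c(OC)c(OC)c1)C=C3OC
F6 | step 3 | (2R,3R)-6-methoxy-3-methyl-2-(3,4,5-trimethoxyphenyl)-2,3-dihydro-1-benzofuran | c1cc2c(cc1OC)O[C@@H](c1cc(OC)c(OC)c(OC)c1)[C@@H]2C
F7 | step 3 | (2R,3R)-5-bromo-6-methoxy-3-methyl-2-(3,4,5-trimethoxyphenyl)-2,3-dihydro-1-benzofuran | Brc1cc2c(cc1OC)O[C@@H](c1cc(OC)c(OC)c(OC)c1)[C@@H]2C
F8 | step 4 | 5-[(1R,2R)-1-{[(E)-1,2-dichloroethenyl]oxy}-2-methylbut-3-yn-1-yl]-1,2,3-trimethoxybenzene | C#C[C@@H](C)[C@@H](O/C(Cl)=C\Cl)c1cc(OC)c(OC)c(OC)c1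
F9 | step 4 | 5-[(1R,2R)-1-(ethynyloxy)-2-methylbut-3-yn-1-yl]-1,2,3-trimethoxybenzene | C#C[C@@H](C)[C@@H](OC#C)c1cc(OC)c(OC)c(OC)c1
F10 | step 4 | methoxyethyne | COC#C
F11 | step 4 | (E)-1-methoxypent-3-en-1-yne | COC#C/C=C/C
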